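**Retrosynthetic overview**

1. Locants: C1 is the exocyclic carbinol carbon; C2 (bears C1 and the ring O), C3 (anisyl), C4 (OH) and C5 (OCH2) are the ring carbons. The target is cut at the C1–aryl bond into 3,4-dimethoxyphenyllithium and an α-chloro γ-lactol, which is a masked C1 aldehyde with chloride on C2.
2. Enabling feature: the C1 hydroxyl and the ring oxygen on C2 are erythro, and that oxygen reaches C5 through C3–C4. This is the signature of a trans C1–C2 epoxide opened 5-exo at C2 by the C5 hydroxyl. An α-chloro aldehyde gives exactly this epoxide after Cornforth-type aryl addition, so one flask forms the C1–aryl bond, the C1 stereocentre and the oxolane ring (O, C2, C3, C4, C5).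
3. The chloro lactol comes from a γ-butyrolactone by enolate chlorination anti to the C3 aryl group (sets C2) and DIBAL-H reduction. The lactone comes from copper-catalysed aryl Grignard addition to a butenolide, anti to the C4 side arm (sets C3).
4. Only C4 is bought, in (S)-5-(hydroxymethyl)furan-2(5H)-one. C3, C2 and C1 are relayed from it by substrate control.
5. Ring order: the purchased γ-lactone ring (C1, C2, C3, C4, O) is the stereochemical template through steps 1–4 and is opened in step 5. The oxolane ring is formed last, in the same step.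

Key step: step 5

Remark: the chloro lactol is taken to react through its open-chain hydroxy aldehyde tautomer, the usual course of organolithium additions to lactols.

**Step 1**
Reactants: 1 (S)-5-(hydroxymethyl)furan-2(5H)-one; 2 tert-butyl(chloro)diphenylsilane
Product: 3 (S)-5-{[(tert-butyldiphenylsilyl)oxy]methyl}furan-2(5H)-one
Conditions: TBDPSCl, imidazole, CH2Cl2, 0 → 23 °C
Reagents that add atoms: tert-butyl(chloro)diphenylsilane, CC(C)(C)[Si](Cl)(c1ccccc1)c1ccccc1
Why: Imidazole-promoted silyl ether formation on the primary alcohol should leave the base-sensitive C4 stereocentre untouched and installs the bulky side arm that steers step 2 and later becomes the ring oxygen.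

**Step 2**
Reactants: 3 (S)-5-{[(tert-butyldiphenylsilyl)oxy]methyl}furan-2(5H)-one; 4 4-methoxyphenylmagnesium bromide
Product: 6 (4R,5S)-5-{[(tert-butyldiphenylsilyl)oxy]methyl}-4-(4-methoxyphenyl)dihydrofuran-2(3H)-one, via trimethylsilyl ketene acetal 5 (not isolated)
Conditions: 4 (1.5 equiv), CuBr·SMe2 (10 mol %), TMSCl (2 equiv), THF, −78 → −40 °C; then aq NH4Cl
Reagents that add atoms: 4-methoxyphenylmagnesium bromide, COc1ccc([Mg]Br)cc1
Why: Copper-catalysed, TMSCl-accelerated conjugate addition of the aryl Grignard reagent to the butenolide should deliver the aryl group to the face anti to the silyloxymethyl arm, setting C3 as the 4,5-trans lactone, and silyl ketene acetal 5 is hydrolysed to 6 on work-up.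

**Step 3**
Reactants: 6 (4R,5S)-5-{[(tert-butyldiphenylsilyl)oxy]methyl}-4-(4-methoxyphenyl)dihydrofuran-2(3H)-one; 7 N-chlorosuccinimide
Product: 8 (3S,4R,5S)-3-chloro-5-{[(tert-butyldiphenylsilyl)oxy]methyl}-4-(4-methoxyphenyl)dihydrofuran-2(3H)-one
Conditions: LiHMDS, THF, −78 °C; inverse addition to NCS, THF, −78 °C; H2O
Reagents that add atoms: N-chlorosuccinimide, O=C1CCC(=O)N1Cl
Why: Electrophilic α-chlorination of the lithium lactone enolate should occur anti to the adjacent aryl group (the usual 3,4-trans selectivity of β-substituted γ-butyrolactone enolates), which sets C2 with chloride trans to aryl and cis to the CH2OSi arm, also the thermodynamically preferred all-trans arrangement.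

**Step 4**
Reactants: 8 (3S,4R,5S)-3-chloro-5-{[(tert-butyldiphenylsilyl)oxy]methyl}-4-(4-methoxyphenyl)dihydrofuran-2(3H)-one
Product: 9 (3S,4R,5S)-3-chloro-5-{[(tert-butyldiphenylsilyl)oxy]methyl}-4-(4-methoxyphenyl)oxolan-2-ol (anomeric mixture)
Conditions: DIBAL-H, CH2Cl2, −78 °C; Rochelle salt
Reagents that add atoms: none
Why: Partial hydride reduction of a γ-lactone with DIBAL-H at −78 °C should stop at the aluminium hemiacetal, which the α-chloro substituent stabilises, giving the lactol (a masked α-chloro aldehyde) with C2, C3 and C4 unchanged.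

**Step 5**
Reactants: 9 (3S,4R,5S)-3-chloro-5-{[(tert-butyldiphenylsilyl)oxy]methyl}-4-(4-methoxyphenyl)oxolan-2-ol; 10 4-bromo-1,2-dimethoxybenzene
Product: 16 (3S,4R,5S)-5-[(R)-(3,4-dimethoxyphenyl)(hydroxy)methyl]-4-(4-methoxyphenyl)oxolan-3-ol, via 3,4-dimethoxyphenyllithium 11 (not isolated), via open-chain chloro aldehyde 12 (not isolated), via anti-chlorohydrin 13 (not isolated), via silyl epoxide 14 (not isolated), via epoxy diol 15 (not isolated)
Conditions: 10 (2.4 equiv), t-BuLi (4.8 equiv), THF, −78 °C; add 9, −78 → 0 °C, then 23 °C; then TBAF (3 equiv), THF, 23 → 40 °C; H2O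
Reagents that add atoms: 4-bromo-1,2-dimethoxybenzene (as aryllithium 11), COc1ccc(Br)cc1OC
Why: The first equivalent of 11 deprotonates lactol 9, whose lithium lactolate opens to α-chloro aldehyde 12, and the second adds to the C1 carbonyl anti to the C2–Cl dipole (Cornforth/polar Felkin–Anh 1,2-addition, the known behaviour of α-chloro aldehydes towards organolithiums, here on a lactol as in C-aryl glycoside work), which should give anti-chlorohydrin 13 and thus the (R) configuration at C1. On warming, the C1 alkoxide displaces chloride at C2 with inversion (3-exo-tet) to trans-epoxide 14, a closure that proceeds from the extended ground-state conformer of an anti-chlorohydrin. Fluoride then unmasks the C5 oxygen (15), which opens the epoxide at C2 in a 5-exo-tet closure with a second inversion, so the ring oxygen ends where chloride sat: C2 keeps the configuration fixed in step 3, now cis to the C3 aryl group and erythro to the C1 hydroxyl, and the oxolane ring of the target is formed. The step needs epoxide closure to precede any attack of the C5 oxygen on the C2 chloride, which the silyl ether (cleaved only after 14 has formed) and the fast 3-exo closure under basic conditions should secure. It also needs 5-exo attack at C2 to beat 6-endo attack at the benzylic C1, which the basic, Lewis-acid-poor medium should secure because the electron-rich aryl group cannot then assist C1–O ionisation; the C4 alkoxide can reach the epoxide only in 4-exo or 5-endo modes, both slow under base. C3 and C4 are not touched.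

**Compound list**

1 | (S)-5-(hydroxymethyl)furan-2(5H)-one | O=C1C=C[C@@H](CO)O1 | starting material
2 | tert-butyl(chloro)diphenylsilane | CC(C)(C)[Si](Cl)(c1ccccc1)c1ccccc1 | starting material
3 | (S)-5-{[(tert-butyldiphenylsilyl)oxy]methyl}furan-2(5H)-one | O=C1C=C[C@@H](CO[Si](c2ccccc2)(c2ccccc2)C(C)(C)C)O1 | intermediate
4 | 4-methoxyphenylmagnesium bromide | COc1ccc([Mg]Br)cc1 | starting material
5 | tert-butyl{[(2S,3R)-3-(4-methoxyphenyl)-5-[(trimethylsilyl)oxy]-2,3-dihydrofuran-2-yl]methoxy}diphenylsilane (silyl ketene acetal, not isolated) | COc1ccc([C@H]2C=C(O[Si](C)(C)C)O[C@@H]2CO[Si](c3ccccc3)(c3ccccc3)C(C)(C)C)cc1 | intermediate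
6 | (4R,5S)-5-{[(tert-butyldiphenylsilyl)oxy]methyl}-4-(4-methoxyphenyl)dihydrofuran-2(3H)-one (4,5-trans) | COc1ccc([C@H]2CC(=O)O[C@@H]2CO[Si](c3ccccc3)(c3ccccc3)C(C)(C)C)cc1 | intermediate
7 | N-chlorosuccinimide | O=C1CCC(=O)N1Cl | starting material
8 | (3S,4R,5S)-3-chloro-5-{[(tert-butyldiphenylsilyl)oxy]methyl}-4-(4-methoxyphenyl)dihydrofuran-2(3H)-one (3,4-trans, 4,5-trans) | COc1ccc([C@H]2[C@H](Cl)C(=O)O[C@@H]2CO[Si](c3ccccc3)(c3ccccc3)C(C)(C)C)cc1 | intermediate
9 | (3S,4R,5S)-3-chloro-5-{[(tert-butyldiphenylsilyl)oxy]methyl}-4-(4-methoxyphenyl)oxolan-2-ol (anomeric mixture) | COc1ccc([C@H]2[C@H](Cl)C(O)O[C@@H]2CO[Si](c3ccccc3)(c3ccccc3)C(C)(C)C)cc1 | intermediate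
10 | 4-bromo-1,2-dimethoxybenzene | COc1ccc(Br)cc1OC | starting material
11 | 3,4-dimethoxyphenyllithium (not isolated) | [Li]c1ccc(OC)c(OC)c1 | intermediate
12 | (2S,3R,4S)-5-[(tert-butyldiphenylsilyl)oxy]-2-chloro-4-hydroxy-3-(4-methoxyphenyl)pentanal (as lithium alkoxide, not isolated) | COc1ccc([C@@H]([C@H](Cl)C=O)[C@H](O)CO[Si](c3ccccc3)(c3ccccc3)C(C)(C)C)cc1 | intermediate
13 | (1R,2S,3R,4S)-5-[(tert-butyldiphenylsilyl)oxy]-2-chloro-1-(3,4-dimethoxyphenyl)-3-(4-methoxyphenyl)pentane-1,4-diol (1,2-anti chlorohydrin, as dilithium alkoxide, not isolated) | COc1ccc([C@@H]([C@H](Cl)[C@H](O)c2ccc(OC)c(OC)c2)[C@H](O)CO[Si](c3ccccc3)(c3ccccc3)C(C)(C)C)cc1 | intermediate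
14 | (1R,2S)-3-[(tert-butyldiphenylsilyl)oxy]-1-[(2R,3R)-3-(3,4-dimethoxyphenyl)oxiran-2-yl]-1-(4-methoxyphenyl)propan-2-ol (trans-epoxide, as alkoxide, not isolated) | COc1ccc([C@@H]([C@H]2O[C@@H]2c4ccc(OC)c(OC)c4)[C@H](O)CO[Si](c3ccccc3)(c3ccccc3)C(C)(C)C)cc1 | intermediate
15 | (2S,3R)-3-[(2R,3R)-3-(3,4-dimethoxyphenyl)oxiran-2-yl]-3-(4-methoxyphenyl)propane-1,2-diol (as alkoxide, not isolated) | COc1ccc([C@@H]([C@H]2O[C@@H]2c4ccc(OC)c(OC)c4)[C@H](O)CO)cc1 | intermediate
16 | (3S,4R,5S)-5-[(R)-(3,4-dimethoxyphenyl)(hydroxy)methyl]-4-(4-methoxyphenyl)oxolan-3-ol (all-cis ring, erythro C1/C2) | COc1ccc([C@H]2[C@@H]([C@H](O)c3ccc(OC)c(OC)c3)OC[C@H]2O)cc1 | target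

**Step count and risks**

Total steps: 5. Longest linear sequence: 5 steps (1 → 16).

Step 5 is the most likely to fail. Facial selectivity at C1 may erode, or C2 may epimerise through enolisation of the open aldehyde by the basic aryllithium. The C5 oxygen may attack the C2 chloride before the epoxide has closed (after silyl migration), which would invert C2 only once. The benzylic epoxide may also open 6-endo at C1. The fallback sets out from 6, comes back at 16, and makes the same C1–aryl bond by acylation instead of aldehyde addition. The enolate of 6 (KHMDS, THF, −78 °C) is hydroxylated with 2-(phenylsulfonyl)-3-phenyloxaziridine anti to the aryl group to give the hydroxy lactone (3S,4S,5S)-5-{[(tert-butyldiphenylsilyl)oxy]methyl}-3-hydroxy-4-(4-methoxyphenyl)dihydrofuran-2(3H)-one F1. TBAF gives the diol (3S,4S,5S)-3-hydroxy-5-(hydroxymethyl)-4-(4-methoxyphenyl)dihydrofuran-2(3H)-one F2. Mitsunobu cyclodehydration (PPh3, DIAD, THF) joins the C2 oxygen to C5, which lie cis on the lactone, without touching a stereocentre and gives the bicyclic lactone (1S,4S,7R)-7-(4-methoxyphenyl)-2,5-dioxabicyclo[2.2.1]heptan-3-one F3. Its bridgehead α-carbon cannot enolise, so one equivalent of 11 at −78 °C should give the ketone (3,4-dimethoxyphenyl)[(2S,3R,4S)-4-hydroxy-3-(4-methoxyphenyl)oxolan-2-yl]methanone F4. Chelation-controlled reduction with Zn(BH4)2 (Et2O, −20 °C), with zinc bridging the ketone and ring oxygens and hydride arriving from the face away from C3, should then give the erythro alcohol 16.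

Step 3 is next. Proton exchange between product and enolate may lead to over-chlorination, and facial control may be incomplete. The fallback sets out from 6 and comes back at 8. It guarantees monochlorination and sets C2 under thermodynamic control. Claisen formylation (NaH, HCO2Et, THF) gives (4S,5S)-5-{[(tert-butyldiphenylsilyl)oxy]methyl}-3-(hydroxymethylidene)-4-(4-methoxyphenyl)dihydrofuran-2(3H)-one F5. Chlorination of this single acidic position with NCS (CH2Cl2, 0 °C) gives (3R,4R,5S)-3-chloro-5-{[(tert-butyldiphenylsilyl)oxy]methyl}-4-(4-methoxyphenyl)-2-oxooxolane-3-carbaldehyde F6. Deformylation (K2CO3, MeOH, 0 °C) with equilibration of the enolisable C2 centre should then settle on the all-trans chloro lactone 8.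

Step 2 is third. The Grignard reagent may add 1,2 to the lactone carbonyl, or deprotonate the butenolide at the γ-position, which would erode the C4 configuration through the achiral 2-oxidofuran. The fallback sets out from 3 and comes back at 6 with no new compound. It is a rhodium(I)-catalysed Hayashi–Miyaura conjugate addition of 4-methoxyphenylboronic acid ([Rh(cod)OH]2, dioxane/H2O, 50 °C) under nearly neutral conditions, with the same anti delivery steered by the side arm.

**Further compounds**

F1 | step 5 | (3S,4S,5S)-5-{[(tert-butyldiphenylsilyl)oxy]methyl}-3-hydroxy-4-(4-methoxyphenyl)dihydrofuran-2(3H)-one | COc1ccc([C@H]2[C@H](O)C(=O)O[C@@H]2CO[Si](c3ccccc3)(c3ccccc3)C(C)(C)C)cc1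
F2 | step 5 | (3S,4S,5S)-3-hydroxy-5-(hydroxymethyl)-4-(4-methoxyphenyl)dihydrofuran-2(3H)-one | COc1ccc([C@H]2[C@H](O)C(=O)O[C@@H]2CO)cc1
F3 | step 5 | (1S,4S,7R)-7-(4-methoxyphenyl)-2,5-dioxabicyclo[2.2.1]heptan-3-one | COc1ccc([C@H]2[C@H]3C(=O)O[C@@H]2CO3)cc1
F4 | step 5 | (3,4-dimethoxyphenyl)[(2S,3R,4S)-4-hydroxy-3-(4-methoxyphenyl)oxolan-2-yl]methanone | COc1ccc([C@H]2[C@@H](C(=O)c3ccc(OC)c(OC)c3)OC[C@H]2O)cc1
F5 | step 3 | (4S,5S)-5-{[(tert-butyldiphenylsilyl)oxy]methyl}-3-(hydroxymethylidene)-4-(4-methoxyphenyl)dihydrofuran-2(3H)-one | COc1ccc([C@H]2C(=CO)C(=O)O[C@@H]2CO[Si](c3ccccc3)(c3ccccc3)C(C)(C)C)cc1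
F6 | step 3 | (3R,4R,5S)-3-chloro-5-{[(tert-butyldiphenylsilyl)oxy]methyl}-4-(4-methoxyphenyl)-2-oxooxolane-3-carbaldehyde | COc1ccc([C@H]2[C@@](Cl)(C=O)C(=O)O[C@@H]2CO[Si](c3ccccc3)(c3ccccc3)C(C)(C)C)cc1
F0 | step 2 | none | none
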